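Count the partner that the gas feeds in, and set it against the substrate charged.

all flasks: gas 76 mM (held)
- blue: substrate 0.90 M; temperature 40 °C; run made earlier
- north-east: substrate 0.45 M; temperature 40 °C; time 6.0 min
- north-west: substrate 0.45 M; temperature 55 °C; time 6.0 min
- west: substrate 0.45 M; temperature 70 °C; time 6.0 min

blue run (percent of the substrate charged)

| time / s | first product / % | triple product / % | substrate / % | double product / % |
|---|---|---|---|---|
| 10.0 | 5.8 | 0.8 | 94.4 | 0 |
| 15.0 | 8.2 | 0.6 | 91.6 | 1.1 |
| 20.0 | 12.2 | 0 | 86.9 | 0.5 |
| 30.0 | 17.1 | 0 | 82.2 | 0 |
| 40.0 | 23.5 | 1.4 | 74.9 | 0 |

(standard deviation of a reading: 1 percentage point)

- at the start none of partner is dissolved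
- reactions considered so far: substrate + partner -> first product; partner + first product -> double product; partner + double product -> triple product; double product -> decomposed reagent; gas <-> partner
- the earlier runs do not show what temperature does; that part of a forecast is a guess

1. which of these there is most of at the end, counted by the substrate in it, north-east (triple product / substrate / double product / first product)
2. which of these there is most of at the end, counted by the substrate in it, north-west (triple product / substrate / double product / first product)
3. which of these there is most of at the end, counted by the substrate in it, west (triple product / substrate / double product / first product)
4. how much there is at the end of the one of these that leads, in percent of the substrate charged: north-east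
5. how much there is at the end of the one of these that leads, in percent of the substrate charged: north-west
6. how much there is at the end of the one of these that leads, in percent of the substrate charged: west

Partner starts at none and comes from the gas, and each substrate turned into first product takes one. By 40.0 s, blue had lost 0.226 M of substrate, more than the 76 mM of gas at saturation, so partner was being fed through the flask as it reacted. Replacing the curve by its mean gives a feed of 5.65 mM s⁻¹. The scatter of 1 percentage point cannot separate a steady feed from a first-order loss, so the steady feed is this reckoning's own choice.

North-east has the same gas and temperature as blue, so this reckoning gives it the same feed. Feed times time over substrate charged gives 4.52 partner per substrate at 6.0 min: this is the dose. Blue, with twice the substrate of north-east, looks nearly the same, yet it stopped at a dose of 0.251. It read 23.5% first product against 0% double product because that dose is less than one, with 74.9% substrate still there to take the partner. On that feed north-east reaches a dose of one at 1.33 min, earlier than 6.0 min, and beyond that point the reckoning leaves first product as the partner's next taker. Feed into a liquid slows as it nears saturation, so the dose is a ceiling. The dose carries no rate for the step from first product to double product, so this reckoning gives no figure for first product in north-east. What heat does stays a guess.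

The forecast names first product at 80% in north-east, first product at 60% in north-west and double product at 45% in west, holding for north-east that the substrate is converted “and little goes further”.

The flask gives first product at 37.2% in north-east, triple product at 13.4% in north-west and triple product at 5.94% in west.

    substrate + partner → first product (k = 2.90 M⁻¹ s⁻¹, Ea = 41.0 kJ mol⁻¹)
    partner + first product → double product (k = 0.0640 M⁻¹ s⁻¹, Ea = 71.0 kJ mol⁻¹)
    partner + double product → triple product (k = 0.0610 M⁻¹ s⁻¹, Ea = 66.0 kJ mol⁻¹)
    double product → decomposed reagent (k = 0.00930 s⁻¹, Ea = 96.0 kJ mol⁻¹)
    gas ⇌ partner, rate k5*(csat - [partner]) (kL = 0.0740 s⁻¹)
    (constants at 40 °C)

Count partner drawn from the gas as one per first product, two per double product and decomposed reagent, three per triple product, plus what stands dissolved. North-east, with substrate at 0%, has then drawn 1.90 per substrate by 6.0 min against its dose of 4.52, with 0.0630 M partner dissolved. West, read at 1.50 min instead of 6.0 min, has a dose of 1.13 and has drawn 1.08, with first product at 83.5% and substrate at 5.16%.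

The earlier runs and the new flask were generated by integration for substances that don't exist; the scatter is artificial.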